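## Retrosynthetic overview
1. Target 20 comes from 19 by one acidic global deprotection (two aryl MOM ethers, two TBS ethers).
2. The C7–syringyl bond comes from a B-alkyl Suzuki–Miyaura coupling of alkene 17 with aryl bromide 16.
3. The C1–guaiacyl bond and the absolute configuration come from an enantiotopic-group-selective CuH/Pd hydroarylation of the meso-diene 5 with aryl bromide 9.
4. 5 comes from cis-cyclopent-4-ene-1,3-diol by ring cleavage and double methylenation, so the cis-diol becomes the syn-1,3-diol. 9 comes from catechol and 16 from resorcinol.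
5. No ring is formed. Both arenes enter intact, and the only carbocycle (in 1) is opened.

Assumption: the sense of group selection in step 11 must be found by experiment. The route is written for the DTBM-SEGPHOS enantiomer that selects the vinyl group on the (R)-configured carbinol carbon of 5.

## Route

Step 1
Reactants: 1 cis-cyclopent-4-ene-1,3-diol [(1R,3S), meso]
Product: 2 cis-3,5-bis(tert-butyldimethylsilyloxy)cyclopent-1-ene (meso)
Conditions: TBSCl (2.4 equiv), imidazole (5 equiv), DMF, rt
Reagents that add atoms: tert-butyldimethylsilyl chloride (TBSCl), CC(C)(C)[Si](C)(C)Cl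
Why: Corey silylation of both secondary alcohols leaves the cis C–O relation, which later becomes the syn-1,3-diol, untouched.

Step 2
Reactants: 2 cis-3,5-bis(tert-butyldimethylsilyloxy)cyclopent-1-ene
Product: 4 (2R,4S)-2,4-bis(tert-butyldimethylsilyloxy)pentanedial (meso), via secondary ozonide 3 (not isolated)
Conditions: O3, CH2Cl2, −78 °C; then PPh3, −78 °C → rt; used crude
Reagents that add atoms: ozone, [O-][O+]=O
Why: Criegee ozonolysis with reductive work-up cleaves only the ring C=C, so the cis ring diol is unfolded into the acyclic syn (meso) dialdehyde, and no β-leaving group is present that could eliminate.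

Step 3
Reactants: 4 (2R,4S)-2,4-bis(tert-butyldimethylsilyloxy)pentanedial
Product: 5 (3R,5S)-3,5-bis(tert-butyldimethylsilyloxy)hepta-1,6-diene (meso, syn)
Conditions: Ph3PCH3Br (3.0 equiv), KHMDS (2.8 equiv), THF, 0 °C; then 4, −78 → 0 °C
Reagents that add atoms: methyltriphenylphosphonium bromide, C[P+](c1ccccc1)(c1ccccc1)c1ccccc1.[Br-]
Why: Two-directional Wittig methylenation with the salt-free, non-stabilised ylide at low temperature is faster than enolisation of α-silyloxy aldehydes, so the meso relation survives.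

Step 4
Reactants: 6 catechol
Product: 7 2-methoxyphenol (guaiacol)
Conditions: 6 (2 equiv), MeI (1.0 equiv), K2CO3 (1.0 equiv), acetone, reflux; excess 6 washed out with water
Reagents that add atoms: iodomethane, CI
Why: Williamson monomethylation with the diol in excess keeps dimethylation low, and the water-soluble catechol is easily removed.

Step 5
Reactants: 7 2-methoxyphenol
Product: 8 4-bromo-2-methoxyphenol
Conditions: NBS (1.0 equiv), MeCN, 0 °C → rt
Reagents that add atoms: N-bromosuccinimide, O=C1CCC(=O)N1Br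
Why: In this electrophilic aromatic bromination the free OH is the stronger director, so bromine enters para to OH.

Step 6
Reactants: 8 4-bromo-2-methoxyphenol
Product: 9 4-bromo-2-methoxy-1-(methoxymethoxy)benzene
Conditions: MOMCl, i-Pr2NEt, CH2Cl2, 0 °C → rt
Reagents that add atoms: chloromethyl methyl ether (MOMCl), COCCl
Why: O-alkylation of the phenol gives a base-, silane- and borane-stable acetal that falls off together with the TBS groups in the last step.

Step 7
Reactants: 10 resorcinol
Product: 11 1,3-dimethoxybenzene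
Conditions: Me2SO4 (2.3 equiv), K2CO3, acetone, reflux
Reagents that add atoms: dimethyl sulfate, COS(=O)(=O)OC
Why: Exhaustive Williamson O-methylation with the hard electrophile avoids C-methylation of the resorcinol ring.

Step 8
Reactants: 11 1,3-dimethoxybenzene
Product: 14 2,6-dimethoxyphenol, via 2,6-dimethoxyphenyllithium 12 (not isolated), via dimethyl (2,6-dimethoxyphenyl)boronate 13 (not isolated)
Conditions: n-BuLi, THF, 0 °C → rt; B(OMe)3, −78 °C → rt; 30% aq H2O2, 0 °C → rt
Reagents that add atoms: hydrogen peroxide, OO (phenol oxygen of 14); n-butyllithium, [Li]CCCC (Li, only in 12); trimethyl borate, COB(OC)OC (boron unit, only in 13)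
Why: Directed ortho-metalation occurs only at C2 between the two cooperating OMe groups, and borylation followed by 1,2-aryl migration on peroxide oxidation puts oxygen exactly there.

Step 9
Reactants: 14 2,6-dimethoxyphenol
Product: 15 4-bromo-2,6-dimethoxyphenol
Conditions: NBS (1.0 equiv), CHCl3 (1% MeOH, cat. NaH), −45 °C → rt
Reagents that add atoms: N-bromosuccinimide, O=C1CCC(=O)N1Br
Why: At low temperature the phenol/phenoxide directs this electrophilic bromination para to OH, in preference to the positions ortho/para to the OMe groups.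

Step 10
Reactants: 15 4-bromo-2,6-dimethoxyphenol
Product: 16 5-bromo-1,3-dimethoxy-2-(methoxymethoxy)benzene
Conditions: MOMCl, i-Pr2NEt, CH2Cl2, 0 °C → reflux
Reagents that add atoms: chloromethyl methyl ether (MOMCl), COCCl
Why: O-alkylation with the small, highly reactive oxocarbenium precursor works even on the doubly ortho-substituted phenol.

Step 11
Reactants: 5 (3R,5S)-3,5-bis(tert-butyldimethylsilyloxy)hepta-1,6-diene (1.0 equiv); 9 4-bromo-2-methoxy-1-(methoxymethoxy)benzene (1.1 equiv)
Product: 17 (3S,5S)-3,5-bis(tert-butyldimethylsilyloxy)-7-[3-methoxy-4-(methoxymethoxy)phenyl]hept-1-ene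
Conditions: Cu(OAc)2 (5 mol %), DTBM-SEGPHOS (5.5 mol %, antipode chosen for the 3S,5S configuration of 17), [Pd(cinnamyl)Cl]2 (2 mol %), BrettPhos (4.4 mol %), MePh2SiH (2 equiv), NaOSiMe3 (2 equiv), THF, 25–40 °C
Reagents that add atoms: none
Why: Proposed new method: this is an enantiotopic-group-selective version of the CuH/Pd dual-catalytic anti-Markovnikov hydroarylation of terminal alkenes with aryl bromides (the closest known reaction, so far never used to choose between two mirror-image alkenes); the bulky chiral L*CuH adds irreversibly across one vinyl group (H to C2, Cu to C1), and because the hydride goes to the carbon next to the silyloxy stereocentre, the Felkin-type preferred face of the (R)-side vinyl is matched with the ligand pocket while that of the (S)-side vinyl is mismatched, so essentially one primary alkylcopper forms; it has no β-leaving group (OTBS is γ), it transmetallates to (BrettPhos)Pd(Ar)Br, and reductive elimination forms the aryl–C1 bond and thereby fixes the absolute configuration of both carbinol carbons (the reacted centre changes from R to S by CIP priority only), while the minor mono-adduct still carries the fast-reacting vinyl group and is drained to the separable meso bis-adduct, raising the ee as in known group-selective desymmetrisations of divinyl carbinols.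

Step 12
Reactants: 17 (3S,5S)-3,5-bis(tert-butyldimethylsilyloxy)-7-[3-methoxy-4-(methoxymethoxy)phenyl]hept-1-ene; 16 5-bromo-1,3-dimethoxy-2-(methoxymethoxy)benzene
Product: 19 (3S,5R)-3,5-bis(tert-butyldimethylsilyloxy)-7-[3,5-dimethoxy-4-(methoxymethoxy)phenyl]-1-[3-methoxy-4-(methoxymethoxy)phenyl]heptane, via 9-[(3R,5S)-3,5-bis(tert-butyldimethylsilyloxy)-7-[3-methoxy-4-(methoxymethoxy)phenyl]heptyl]-9-borabicyclo[3.3.1]nonane 18 (not isolated)
Conditions: 9-BBN-H (1.5 equiv), THF, 0 °C → rt; then 16, PdCl2(dppf)·CH2Cl2 (5 mol %), 3 M aq K3PO4, THF/DMF, 60 °C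
Reagents that add atoms: 9-borabicyclo[3.3.1]nonane (9-BBN-H), B1C2CCCC1CCC2 (boron unit only in 18; 19 keeps only its hydrogen)
Why: Anti-Markovnikov hydroboration followed by B-alkyl Suzuki–Miyaura coupling forms the second aryl–CH2 bond without touching either stereocentre or the MOM and TBS groups.

Step 13
Reactants: 19 (3S,5R)-3,5-bis(tert-butyldimethylsilyloxy)-7-[3,5-dimethoxy-4-(methoxymethoxy)phenyl]-1-[3-methoxy-4-(methoxymethoxy)phenyl]heptane
Product: 20 (3S,5R)-1-(4-hydroxy-3-methoxyphenyl)-7-(4-hydroxy-3,5-dimethoxyphenyl)heptane-3,5-diol (target)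
Conditions: HCl (1.25 M in MeOH), 45 °C
Reagents that add atoms: none
Why: Acid-catalysed methanolysis (transacetalisation and desilylation) removes both MOM and both TBS groups by O–C(acetal) and O–Si cleavage, so the carbinol C–O bonds and their configuration stay intact, and excess MeOH traps formaldehyde as its dimethyl acetal.

## Compound list
1 | cis-cyclopent-4-ene-1,3-diol, (1R,3S), meso | O[C@@H]1C[C@H](O)C=C1 | starting material
2 | cis-3,5-bis(tert-butyldimethylsilyloxy)cyclopent-1-ene (meso) | CC(C)(C)[Si](C)(C)O[C@@H]1C[C@H](O[Si](C)(C)C(C)(C)C)C=C1 | intermediate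
3 | secondary ozonide of 2: cis-2,4-bis(tert-butyldimethylsilyloxy)-6,7,8-trioxabicyclo[3.2.1]octane | O1OC2OC1[C@H](O[Si](C)(C)C(C)(C)C)C[C@@H]2O[Si](C)(C)C(C)(C)C | intermediate (not isolated)
4 | (2R,4S)-2,4-bis(tert-butyldimethylsilyloxy)pentanedial (meso) | O=C[C@H](O[Si](C)(C)C(C)(C)C)C[C@H](O[Si](C)(C)C(C)(C)C)C=O | intermediate
5 | (3R,5S)-3,5-bis(tert-butyldimethylsilyloxy)hepta-1,6-diene (meso, syn) | C=C[C@H](O[Si](C)(C)C(C)(C)C)C[C@H](O[Si](C)(C)C(C)(C)C)C=C | intermediate
6 | catechol | Oc1ccccc1O | starting material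
7 | 2-methoxyphenol | COc1ccccc1O | intermediate
8 | 4-bromo-2-methoxyphenol | COc1cc(Br)ccc1O | intermediate
9 | 4-bromo-2-methoxy-1-(methoxymethoxy)benzene | COCOc1ccc(Br)cc1OC | intermediate
10 | resorcinol | Oc1cccc(O)c1 | starting material
11 | 1,3-dimethoxybenzene | COc1cccc(OC)c1 | intermediate
12 | 2,6-dimethoxyphenyllithium | [Li]c1c(OC)cccc1OC | intermediate (not isolated)
13 | dimethyl (2,6-dimethoxyphenyl)boronate | COB(OC)c1c(OC)cccc1OC | intermediate (not isolated)
14 | 2,6-dimethoxyphenol | COc1cccc(OC)c1O | intermediate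
15 | 4-bromo-2,6-dimethoxyphenol | COc1cc(Br)cc(OC)c1O | intermediate
16 | 5-bromo-1,3-dimethoxy-2-(methoxymethoxy)benzene | COCOc1c(OC)cc(Br)cc1OC | intermediate
17 | (3S,5S)-3,5-bis(tert-butyldimethylsilyloxy)-7-[3-methoxy-4-(methoxymethoxy)phenyl]hept-1-ene | COCOc1ccc(CC[C@H](O[Si](C)(C)C(C)(C)C)C[C@H](O[Si](C)(C)C(C)(C)C)C=C)cc1OC | intermediate
18 | 9-[(3R,5S)-3,5-bis(tert-butyldimethylsilyloxy)-7-[3-methoxy-4-(methoxymethoxy)phenyl]heptyl]-9-borabicyclo[3.3.1]nonane | COCOc1ccc(CC[C@H](O[Si](C)(C)C(C)(C)C)C[C@H](O[Si](C)(C)C(C)(C)C)CCB2C3CCCC2CCC3)cc1OC | intermediate (not isolated)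
19 | (3S,5R)-3,5-bis(tert-butyldimethylsilyloxy)-7-[3,5-dimethoxy-4-(methoxymethoxy)phenyl]-1-[3-methoxy-4-(methoxymethoxy)phenyl]heptane | COCOc1ccc(CC[C@H](O[Si](C)(C)C(C)(C)C)C[C@H](O[Si](C)(C)C(C)(C)C)CCc2cc(OC)c(OCOC)c(OC)c2)cc1OC | intermediate
20 | (3S,5R)-1-(4-hydroxy-3-methoxyphenyl)-7-(4-hydroxy-3,5-dimethoxyphenyl)heptane-3,5-diol | COc1cc(CC[C@H](O)C[C@H](O)CCc2cc(OC)c(O)c(OC)c2)ccc1O | target

## Step count
Total step count: 13.

Longest linear sequence: 6 steps. All three branches are equally long:
- Core branch: steps 1, 2, 3, 11, 12, 13.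
- Guaiacyl branch: steps 4, 5, 6, 11, 12, 13.
- Syringyl branch: steps 7, 8, 9, 10, 12, 13.

## Three steps most likely to fail

**Step 11 (the new desymmetrising hydroarylation).** The group selectivity may be low, or Heck and ArBr-reduction side paths may compete. The fallback uses known chemistry only, sets out from 9 and comes back at 17, and the branch of steps 1–3 is then not needed. A Jeffery–Heck reaction of 9 with allyl alcohol (Pd(OAc)2, n-Bu4NCl, NaHCO3, DMF, 90 °C) gives 3-[3-methoxy-4-(methoxymethoxy)phenyl]propanal F1. Brown allylation with (+)-Ipc2B(allyl), the allylborane made from (−)-α-pinene (Et2O, −78 °C; NaOH/H2O2), gives (3S)-1-[3-methoxy-4-(methoxymethoxy)phenyl]hex-5-en-3-ol F2. Boc2O/DMAP converts this into the tert-butyl carbonate F3. Bartlett–Smith iodocarbonate cyclisation (IBr, toluene, −85 °C, cold enough to outrun arene iodination) gives the cis-configured (4S,6S)-4-(iodomethyl)-6-{2-[3-methoxy-4-(methoxymethoxy)phenyl]ethyl}-1,3-dioxan-2-one F4. K2CO3/MeOH turns it into the syn-epoxy alcohol (2S)-4-[3-methoxy-4-(methoxymethoxy)phenyl]-1-[(2S)-oxiran-2-yl]butan-2-ol F5, and TBSCl/imidazole gives its silyl ether F6. Dimethylsulfonium methylide (Me3SI, n-BuLi, THF, −10 °C → rt) homologates the terminal epoxide by one carbon to the allylic alcohol (3S,5S)-5-(tert-butyldimethylsilyloxy)-7-[3-methoxy-4-(methoxymethoxy)phenyl]hept-1-en-3-ol F7. A second silylation (TBSCl, imidazole) gives 17.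

**Step 3 (double Wittig on the epimerisable dialdehyde).** Any epimerisation would destroy the meso relation. The fallback sets out from 4 and comes back at 5 by an addition–elimination sequence instead of an ylide. Double addition of the weakly basic Me3SiCH2MgCl (THF, −78 °C) gives 3,5-bis(tert-butyldimethylsilyloxy)-1,7-bis(trimethylsilyl)heptane-2,6-diol F8 as a mixture of carbinol epimers, which does not matter here. A double Peterson syn-elimination (KH, THF, 0 °C) then gives 5.

**Step 9 (regioselective para-bromination of 14).** Attack ortho/para to the OMe groups or overbromination may compete. The fallback sets out from 14 and comes back at 19, replacing electronic control by steric control. MOM protection of 14 (MOMCl, i-Pr2NEt) gives 1,3-dimethoxy-2-(methoxymethoxy)benzene F9. Iridium-catalysed C–H borylation ([Ir(OMe)(cod)]2, dtbpy, B2pin2, THF, 80 °C) can only reach the one position without an ortho substituent and gives 2-[3,5-dimethoxy-4-(methoxymethoxy)phenyl]-4,4,5,5-tetramethyl-1,3,2-dioxaborolane F10. Copper-catalysed iododeboronation under near-neutral conditions (CuI, 1,10-phenanthroline, KI, MeOH/H2O, air, 80 °C) gives 5-iodo-1,3-dimethoxy-2-(methoxymethoxy)benzene F11. This iodide takes the place of 16 in the coupling with 18 under the conditions of step 12 and gives 19.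

## Further compounds
F1 | step 11 | 3-[3-methoxy-4-(methoxymethoxy)phenyl]propanal | COCOc1ccc(CCC=O)cc1OC
F2 | step 11 | (3S)-1-[3-methoxy-4-(methoxymethoxy)phenyl]hex-5-en-3-ol | COCOc1ccc(CC[C@H](O)CC=C)cc1OC
F3 | step 11 | tert-butyl (3S)-1-[3-methoxy-4-(methoxymethoxy)phenyl]hex-5-en-3-yl carbonate | COCOc1ccc(CC[C@H](OC(=O)OC(C)(C)C)CC=C)cc1OC
F4 | step 11 | (4S,6S)-4-(iodomethyl)-6-{2-[3-methoxy-4-(methoxymethoxy)phenyl]ethyl}-1,3-dioxan-2-one | COCOc1ccc(CC[C@H]2C[C@@H](CI)OC(=O)O2)cc1OC
F5 | step 11 | (2S)-4-[3-methoxy-4-(methoxymethoxy)phenyl]-1-[(2S)-oxiran-2-yl]butan-2-ol | COCOc1ccc(CC[C@H](O)C[C@H]2CO2)cc1OC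
F6 | step 11 | tert-butyldimethylsilyl ether of F5 | COCOc1ccc(CC[C@H](O[Si](C)(C)C(C)(C)C)C[C@H]2CO2)cc1OC
F7 | step 11 | (3S,5S)-5-(tert-butyldimethylsilyloxy)-7-[3-methoxy-4-(methoxymethoxy)phenyl]hept-1-en-3-ol | COCOc1ccc(CC[C@H](O[Si](C)(C)C(C)(C)C)C[C@H](O)C=C)cc1OC
F8 | step 3 | 3,5-bis(tert-butyldimethylsilyloxy)-1,7-bis(trimethylsilyl)heptane-2,6-diol (3,5-syn; C2/C6 epimer mixture) | C[Si](C)(C)CC(O)[C@H](O[Si](C)(C)C(C)(C)C)C[C@H](O[Si](C)(C)C(C)(C)C)C(O)C[Si](C)(C)C
F9 | step 9 | 1,3-dimethoxy-2-(methoxymethoxy)benzene | COCOc1c(OC)cccc1OC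
F10 | step 9 | 2-[3,5-dimethoxy-4-(methoxymethoxy)phenyl]-4,4,5,5-tetramethyl-1,3,2-dioxaborolane | COCOc1c(OC)cc(B2OC(C)(C)C(C)(C)O2)cc1OC
F11 | step 9 | 5-iodo-1,3-dimethoxy-2-(methoxymethoxy)benzene | COCOc1c(OC)cc(I)cc1OC
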